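## Retrosynthetic overview

1. The core is a cis-fused 3,7-dioxabicyclo[3.3.0]octane with ring A = C1–C2–O3–C4–C5 and ring B = C1–C8–O7–C6–C5. OAc on C1 and the guaiacyl groups on C2 and C6 all lie on the convex face. The endgame is C1–OH acetylation, then phenol deallylation.
2. The key disconnection is aryl–C6. C6 is bound to O7, so it is a latent oxocarbenium carbon (O7=C6) that can take a guaiacyl group from an aryl fluoroborate. The fold of the bicycle and the C1 oxygen, which lies 1,3-cis to the incoming group, both direct attack to the convex face.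
3. The cation is grown in the same flask from an open-chain epoxy diol acetal. C4–OH opens the C1–C2 oxirane at benzylic C2 (ring A first), then C8–OH captures acetal carbon C6 (ring B second). Every other O/C pairing would close a four-membered ring.
4. The oxirane (C1, C2) comes from Sharpless epoxidation of an (E)-2-arylidene-1,4-diol. That diol comes from iBu2AlH reduction of an (E)-arylidene butyrolactone, made by aldol condensation of O-allylvanillin with a 4-(dimethoxymethyl)butyrolactone.
5. C5 comes from organocatalytic α-hydroxymethylation of methyl 4-oxobutanoate. The aryl donor comes from a commercial guaiacyl boronic ester.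

Key step: step 8

Assumption: 4 and 10 are taken as catalogue compounds, and the locants C1–C8 of the bicyclic core are kept for the same carbons in all open-chain and monocyclic precursors.

## Route

Step 1
Reactants: 1 methyl 4-oxobutanoate
Product: 3 (4R)-4-(dimethoxymethyl)oxolan-2-one, via hydroxy aldehyde 2 (not isolated)
Conditions: 37% aq. HCHO (3 equiv), (S)-α,α-diphenylprolinol trimethylsilyl ether (10 mol%), toluene/pH 7 phosphate buffer, rt; organic phase, then HC(OMe)3 (3 equiv), MeOH, CSA (5 mol%), 0 °C to rt; then toluene, 50 °C, MeOH distilled off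
Reagents that add atoms: formaldehyde, C=O; trimethyl orthoformate, COC(OC)OC
Why: Enamine catalysis (organocatalytic asymmetric α-hydroxymethylation of an aldehyde): the (E)-enamine of 1 should meet formaldehyde on the face away from the CPh2(OSiMe3) group of the (S)-catalyst, which sets C5 as (R), and the labile aldol 2 is trapped at once as its dimethyl acetal, whose γ-hydroxy ester lactonises.

Step 2
Reactants: 3 (4R)-4-(dimethoxymethyl)oxolan-2-one; 4 4-(allyloxy)-3-methoxybenzaldehyde
Product: 5 (3S,4R)-3-{[4-(allyloxy)-3-methoxyphenyl](hydroxy)methyl}-4-(dimethoxymethyl)oxolan-2-one (3,4-trans, both carbinol epimers)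
Conditions: LiN(iPr)2 (1.05 equiv), THF, −78 °C; then 4; AcOH quench at −78 °C
Reagents that add atoms: none
Why: Lithium enolate aldol addition, in which the aldehyde should approach anti to the acetal substituent (3,4-trans); the two new centres are removed in step 3, so their ratio does not matter.

Step 3
Reactants: 5 aldol adduct
Product: 7 (3E,4R)-3-[4-(allyloxy)-3-methoxybenzylidene]-4-(dimethoxymethyl)oxolan-2-one, via mesylate 6 (not isolated)
Conditions: MsCl (1.3 equiv), Et3N (1.5 equiv), CH2Cl2, 0 °C; then DBU (1.2 equiv), 0 °C to rt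
Reagents that add atoms: none
Why: Mesylation followed by E1cB elimination should funnel both carbinol epimers to the more stable (E)-arylidene lactone (aryl anti to the carbonyl carbon, syn to C5), as is usual for α-arylidene butyrolactone lignans, and DBU is too weak a base to remove the γ-hydrogen on C5.

Step 4
Reactants: 7 (E)-arylidene lactone
Product: 8 (2E,3R)-2-[4-(allyloxy)-3-methoxybenzylidene]-3-(dimethoxymethyl)butane-1,4-diol
Conditions: iBu2AlH (4.5 equiv), CH2Cl2, −78 to 0 °C; aq. potassium sodium tartrate
Reagents that add atoms: none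
Why: 1,2-Reduction of an α,β-unsaturated lactone by iBu2AlH gives the allylic/homoallylic diol without touching the alkene geometry, the acetal, the allyl ether or C5, and the neutral work-up avoids transacetalisation.

Step 5
Reactants: 8 (E)-diol
Product: 9 (2S)-2-{(2S,3S)-3-[4-(allyloxy)-3-methoxyphenyl]-2-(hydroxymethyl)oxiran-2-yl}-3,3-dimethoxypropan-1-ol
Conditions: Ti(OiPr)4 (20 mol%), L-(+)-diethyl tartrate (24 mol%), t-BuOOH (2 equiv, decane), 4 Å MS, CH2Cl2, −25 °C; chromatography on Et3N-deactivated SiO2
Reagents that add atoms: tert-butyl hydroperoxide, CC(C)(C)OO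
Why: Sharpless asymmetric epoxidation: the L-(+)-tartrate catalyst bound to C8–OH should deliver oxygen to the face that gives the (2S,3S)-oxirane, as with (E)-2-alkylcinnamyl alcohols, so C1 and C2 are set by reagent control, and the allyl ether, which is not an allylic alcohol, is left alone.

Step 6
Reactants: 10 2-methoxy-4-(4,4,5,5-tetramethyl-1,3,2-dioxaborolan-2-yl)phenol
Product: 11 2-[4-(allyloxy)-3-methoxyphenyl]-4,4,5,5-tetramethyl-1,3,2-dioxaborolane
Conditions: allyl bromide (1.2 equiv), K2CO3 (1.5 equiv), acetone, 50 °C
Reagents that add atoms: allyl bromide, C=CCBr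
Why: Williamson ether synthesis on a phenol; the pinacol boronate tolerates K2CO3 in acetone.

Step 7
Reactants: 11 allyl ether boronate
Product: 12 potassium [4-(allyloxy)-3-methoxyphenyl]trifluoroborate
Conditions: KHF2 (4.5 equiv), MeOH/H2O, rt; repeated evaporation from aq. MeOH
Reagents that add atoms: potassium hydrogen difluoride, [K+].[F-].F
Why: Standard exchange of a pinacol boronate into the crystalline potassium trifluoroborate with KHF2, with pinacol leaving as its water azeotrope.

Step 8
Reactants: 9 open-chain epoxy diol acetal; 12 potassium aryltrifluoroborate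
Product: 15 (1S,2R,5R,6S)-2,6-bis[4-(allyloxy)-3-methoxyphenyl]-3,7-dioxabicyclo[3.3.0]octan-1-ol, via oxolane diol acetal 13 (not isolated), via bicyclic methyl acetal 14 (not isolated)
Conditions: 12 (2.5 equiv), BF3·OEt2 (3 equiv), CH2Cl2, 0 °C, 15 min; −78 °C, 9 in CH2Cl2 added slowly; to −30 °C; aq. NaHCO3
Reagents that add atoms: none
Why: Proposed new method: the aryldifluoroborane made from 12 and BF3·OEt2 activates the oxirane of 9, C4–OH opens it at benzylic C2 in a 5-endo-tet closure (ring A, 13), the acetal ionises and C8–OH adds to the methoxycarbenium carbon C6 in a 5-exo-trig closure (ring B, 14), a second ionisation gives the bicyclic oxocarbenium ion O7=C6, and the aryl group moves from a fluoroborate held on the freed C1 oxygen to C6 with loss of boron from the ipso carbon. The closest known reaction types are the acid-induced 5-endo cyclisation of 4-aryl-3,4-epoxy alcohols to 2-aryl-3-hydroxyoxolanes, the BF3-promoted aryl transfer from potassium aryltrifluoroborates to oxocarbenium ions made from acetals, the hydroxyl-directed Petasis-type borate transfer and the acid-mediated C-arylation of furofuran lactols of the samin type, and what is new is their union in one flask on an open-chain substrate. C2 is set by inversion of the (S)-oxirane carbon through backside attack of the CH2OH that lies anti to the oxirane oxygen, C1 keeps its C–O bond, C5 is untouched, and C6 is set by attack on the convex face of the cis-fused bicycle, which is also the face on which the C1–O–B tether can deliver the aryl group through a six-membered transition state. The step needs chemoselectivity among three hydroxyls and two electrophilic carbons, and the skeleton secures it because C4–OH with C6, C8–OH with C2 and C1–OH with C6 would each close a four-membered ring. Regioselectivity on the arene is fixed by ipso substitution of boron, which free guaiacol could not guarantee, and an early aryl transfer to the acyclic methoxycarbenium ion should be harmless because the resulting 4-alkoxybenzyl methyl ether re-ionises and C8–OH still closes ring B. Keeping the mixture at or below −30 °C should prevent ionisation of the two 4-alkoxybenzylic C–O bonds of 15, so that C2 and C6 are not epimerised.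

Step 9
Reactants: 15 tertiary alcohol
Product: 16 (1S,2R,5R,6S)-2,6-bis[4-(allyloxy)-3-methoxyphenyl]-3,7-dioxabicyclo[3.3.0]octan-1-yl acetate
Conditions: Ac2O (5 equiv), DMAP (0.5 equiv), Et3N (6 equiv), CH2Cl2, 40 °C
Reagents that add atoms: acetic anhydride, CC(=O)OC(C)=O
Why: DMAP-catalysed (Steglich-type) acylation reaches the only free hydroxyl, the convex-face tertiary C1–OH, under basic conditions that break no bond to a stereocentre and cannot ionise the benzylic ethers.

Step 10
Reactants: 16 diallyl ether acetate
Product: 17 1-acetoxypinoresinol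
Conditions: Pd(PPh3)4 (5 mol%), morpholine (6 equiv), THF, rt
Reagents that add atoms: none
Why: Tsuji–Trost-type deallylation: zerovalent palladium ionises the two aryl allyl ethers to π-allyl complexes that morpholine intercepts, under neutral and non-reductive conditions that leave the tertiary acetate, the benzylic ring C–O bonds and all four stereocentres untouched.

## Compound list

1 | methyl 4-oxobutanoate | COC(=O)CCC=O | starting material
2 | methyl (3R)-3-formyl-4-hydroxybutanoate | COC(=O)C[C@H](CO)C=O | intermediate
3 | (4R)-4-(dimethoxymethyl)oxolan-2-one | O=C1OC[C@H](C(OC)OC)C1 | intermediate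
4 | 4-(allyloxy)-3-methoxybenzaldehyde (O-allylvanillin) | COc1cc(C=O)ccc1OCC=C | starting material
5 | (3S,4R)-3-{[4-(allyloxy)-3-methoxyphenyl](hydroxy)methyl}-4-(dimethoxymethyl)oxolan-2-one, carbinol epimers | O=C1OC[C@H](C(OC)OC)[C@H]1C(O)c2ccc(OCC=C)c(OC)c2 | intermediate
6 | methanesulfonate of 5 | O=C1OC[C@H](C(OC)OC)[C@H]1C(OS(C)(=O)=O)c2ccc(OCC=C)c(OC)c2 | intermediate
7 | (3E,4R)-3-[4-(allyloxy)-3-methoxybenzylidene]-4-(dimethoxymethyl)oxolan-2-one | O=C1OC[C@H](C(OC)OC)/C1=C\c2ccc(OCC=C)c(OC)c2 | intermediate
8 | (2E,3R)-2-[4-(allyloxy)-3-methoxybenzylidene]-3-(dimethoxymethyl)butane-1,4-diol | OC/C(=C/c1ccc(OCC=C)c(OC)c1)[C@H](CO)C(OC)OC | intermediate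
9 | (2S)-2-{(2S,3S)-3-[4-(allyloxy)-3-methoxyphenyl]-2-(hydroxymethyl)oxiran-2-yl}-3,3-dimethoxypropan-1-ol | OC[C@@]1(O[C@H]1c2ccc(OCC=C)c(OC)c2)[C@H](CO)C(OC)OC | intermediate
10 | 2-methoxy-4-(4,4,5,5-tetramethyl-1,3,2-dioxaborolan-2-yl)phenol | COc1cc(B2OC(C)(C)C(C)(C)O2)ccc1O | starting material
11 | 2-[4-(allyloxy)-3-methoxyphenyl]-4,4,5,5-tetramethyl-1,3,2-dioxaborolane | COc1cc(B2OC(C)(C)C(C)(C)O2)ccc1OCC=C | intermediate
12 | potassium [4-(allyloxy)-3-methoxyphenyl]trifluoroborate | COc1cc([B-](F)(F)F)ccc1OCC=C.[K+] | intermediate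
13 | (2R,3S,4S)-2-[4-(allyloxy)-3-methoxyphenyl]-4-(dimethoxymethyl)-3-(hydroxymethyl)oxolan-3-ol | OC[C@]1(O)[C@@H](c2ccc(OCC=C)c(OC)c2)OC[C@@H]1C(OC)OC | intermediate
14 | (1S,2R,5S)-2-[4-(allyloxy)-3-methoxyphenyl]-6-methoxy-3,7-dioxabicyclo[3.3.0]octan-1-ol, both anomers at C6 | COC1OC[C@]2(O)[C@@H](c3ccc(OCC=C)c(OC)c3)OC[C@H]12 | intermediate
15 | (1S,2R,5R,6S)-2,6-bis[4-(allyloxy)-3-methoxyphenyl]-3,7-dioxabicyclo[3.3.0]octan-1-ol | COc1cc([C@H]2OC[C@]3(O)[C@@H](c4ccc(OCC=C)c(OC)c4)OC[C@H]23)ccc1OCC=C | intermediate
16 | (1S,2R,5R,6S)-2,6-bis[4-(allyloxy)-3-methoxyphenyl]-3,7-dioxabicyclo[3.3.0]octan-1-yl acetate | COc1cc([C@H]2OC[C@]3(OC(C)=O)[C@@H](c4ccc(OCC=C)c(OC)c4)OC[C@H]23)ccc1OCC=C | intermediate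
17 | 1-acetoxypinoresinol, (1S,2R,5R,6S) | COc1cc([C@H]2OC[C@]3(OC(C)=O)[C@@H](c4ccc(O)c(OC)c4)OC[C@H]23)ccc1O | target

## Step count and risks

Total step count: 10. Longest linear sequence: 8 (steps 1–5 and 8–10, from methyl 4-oxobutanoate).

**Step 8 (proposed new method).**
- Possible failures:
  - A semipinacol shift of the activated oxirane may outrun ring closure.
  - Liberated methanol and HF may protodeboronate the electron-rich aryl borane.
  - The benzylic C–O bonds may ionise, with loss of configuration at C2 or C6.
- The fallback uses known chemistry only. It takes the cascade apart and brings the aryl group in as a carbanion. It sets out from 9 and comes back at 15.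
- Catalytic CSA in CH2Cl2 at 0 °C closes both rings of 9, and the bicyclic methyl acetal 14 is isolated.
- Aqueous acetic acid in THF hydrolyses 14 to the lactol (1S,2R,5S)-2-[4-(allyloxy)-3-methoxyphenyl]-3,7-dioxabicyclo[3.3.0]octane-1,6-diol F1.
- Commercial 4-bromo-2-methoxyphenol is allylated (allyl bromide, K2CO3) to 1-(allyloxy)-4-bromo-2-methoxybenzene F2. Mg in THF then converts it into [4-(allyloxy)-3-methoxyphenyl]magnesium bromide F3.
- An excess of F3 adds to the open hydroxy aldehyde form of F1. This gives (2R,3S,4R)-2-[4-(allyloxy)-3-methoxyphenyl]-4-{[4-(allyloxy)-3-methoxyphenyl](hydroxy)methyl}-3-(hydroxymethyl)oxolan-3-ol F4 as a mixture at the new carbinol.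
- Catalytic PPTS in CH2Cl2 at 0 °C ionises only this 4-alkoxybenzylic alcohol. C8–OH then closes ring B with the aryl group on the convex face, the usual cyclodehydration endgame of furofuran lignans, to give 15.

**Step 5.**
- Possible failures:
  - The 1,4-diol may sequester the titanium catalyst, or the resident C5 centre may be mismatched with it, either of which would erode facial selectivity.
  - External alcohols may open the electron-rich oxirane.
- Partial closure of 9 to 13 during this step would do no harm, because 13 lies on the path of step 8.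
- The fallback replaces reagent control by substrate control on a ring. It sets out from 8 and comes back at 14.
- Catalytic PPTS in CH2Cl2 lets C8–OH displace one methoxy group, giving {(3R,4E)-4-[4-(allyloxy)-3-methoxybenzylidene]-2-methoxyoxolan-3-yl}methanol F5, in which ring B is already closed.
- Dimethyldioxirane in acetone/CH2Cl2 at −40 °C should attack the exocyclic trisubstituted alkene on the ring face anti to the neighbouring CH2OH. This gives {(2S,3S,7S)-2-[4-(allyloxy)-3-methoxyphenyl]-6-methoxy-1,5-dioxaspiro[2.4]heptan-7-yl}methanol F6.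
- A trace of CSA lets the CH2OH open F6 at the benzylic carbon with inversion to give 14, which then enters the conditions of step 8 in place of 9.

**Step 1.**
- Possible failures: the β-hydroxy aldehyde may dehydrate or racemise by enolisation during the telescoped acetalisation, and lactonisation may stay incomplete.
- The fallback sets C5 by transition-metal catalysis on a preformed lactone. It sets out from commercial furan-2(5H)-one in place of 1 and comes back at 3.
- Rhodium-catalysed asymmetric conjugate addition (Hayashi–Miyaura reaction) uses potassium vinyltrifluoroborate, Rh(acac)(C2H4)2 and (S)-BINAP in aqueous dioxane. It should give (4S)-4-ethenyloxolan-2-one F7.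
- Ozonolysis (O3, CH2Cl2/MeOH, −78 °C, then Me2S) gives (3R)-5-oxooxolane-3-carbaldehyde F8.
- F8 is acetalised without isolation (HC(OMe)3, MeOH, catalytic CSA) to 3.

## Further compounds

F1 | step 8 | (1S,2R,5S)-2-[4-(allyloxy)-3-methoxyphenyl]-3,7-dioxabicyclo[3.3.0]octane-1,6-diol (lactol, both anomers) | OC1OC[C@]2(O)[C@@H](c3ccc(OCC=C)c(OC)c3)OC[C@H]12
F2 | step 8 | 1-(allyloxy)-4-bromo-2-methoxybenzene | COc1cc(Br)ccc1OCC=C
F3 | step 8 | [4-(allyloxy)-3-methoxyphenyl]magnesium bromide | COc1cc([Mg]Br)ccc1OCC=C
F4 | step 8 | (2R,3S,4R)-2-[4-(allyloxy)-3-methoxyphenyl]-4-{[4-(allyloxy)-3-methoxyphenyl](hydroxy)methyl}-3-(hydroxymethyl)oxolan-3-ol (carbinol epimers) | OC[C@]1(O)[C@@H](c2ccc(OCC=C)c(OC)c2)OC[C@@H]1C(O)c3ccc(OCC=C)c(OC)c3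
F5 | step 5 | {(3R,4E)-4-[4-(allyloxy)-3-methoxybenzylidene]-2-methoxyoxolan-3-yl}methanol (both anomers) | COC1OC/C(=C/c2ccc(OCC=C)c(OC)c2)[C@@H]1CO
F6 | step 5 | {(2S,3S,7S)-2-[4-(allyloxy)-3-methoxyphenyl]-6-methoxy-1,5-dioxaspiro[2.4]heptan-7-yl}methanol (both anomers) | COC1OC[C@@]2(O[C@H]2c3ccc(OCC=C)c(OC)c3)[C@@H]1CO
F7 | step 1 | (4S)-4-ethenyloxolan-2-one | O=C1OC[C@H](C=C)C1
F8 | step 1 | (3R)-5-oxooxolane-3-carbaldehyde | O=C1OC[C@H](C=O)C1
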